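**Retrosynthetic overview**

1. The target comes from the 8‑benzyloxy‑5‑hydroxyflavone 13 by methylation of the chelated 5‑OH and hydrogenolysis of the 8‑O‑benzyl group.
2. The strategy rests on ring A (C4a, C5, C6, C7, C8, C8a): C5–C8 all carry oxygen, a para pair at C5/C8 flanking vicinal methoxyls at C6/C7. These four carbons are the four carbons of dimethyl squarate, and C4a/C8a are C5/C6 of a preformed γ‑pyrone.
3. 13 comes from thermal ring expansion of the 4‑benzyloxy‑4‑pyranonylcyclobutenone 10, which forms C4a–C5 and closes ring A last.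
4. 10 comes from O‑benzylation of the adduct of the C6‑lithiated 2‑aryl‑4‑pyranone 5 with dimethyl squarate (bond C8–C8a).
5. 5 (ring C, with ring B bought) comes from acylation of the enolate of 4‑methoxybut‑3‑en‑2‑one with 3,4,5‑trimethoxybenzoyl chloride and cyclisation. Ring order: B (purchased), C, A.

Key step: step 4

Remark: the target has no stereocentre, so the given structure is a single achiral compound. The quaternary carbinol carbon of 8 and 10 is made racemic and is destroyed in step 4.

**Route**

Step 1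
Reactants: 1 (E)-4-methoxybut-3-en-2-one; 2 3,4,5-trimethoxybenzoyl chloride
Product: 5 2-(3,4,5-trimethoxyphenyl)-4H-pyran-4-one, via lithium enolate 3 (not isolated), via acyclic diketone 4 (not isolated)
Conditions: 1 (2.1 equiv), LiHMDS (2.1 equiv), THF, −78 °C; 2 (1 equiv), −78 °C; aq. NH4Cl; crude, TFA (cat.), PhMe, rt
Reagents that add atoms: none
Why: Claisen-type C-acylation of the kinetic lithium enolate by the aroyl chloride (the second equivalent of enolate takes up the acidic diketone proton), followed by acid-catalysed 6-endo oxa-Michael addition of the enol oxygen to the β-methoxyenone and loss of methanol, is the established enolate-acylation route to 2-substituted γ-pyrones.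

Step 2
Reactants: 5 2-(3,4,5-trimethoxyphenyl)-4H-pyran-4-one; 6 dimethyl squarate
Product: 8 rac-4-hydroxy-2,3-dimethoxy-4-[4-oxo-6-(3,4,5-trimethoxyphenyl)-4H-pyran-2-yl]cyclobut-2-en-1-one, via lithiopyranone 7 (not isolated)
Conditions: LiTMP (1.1 equiv, from TMPH/n-BuLi), THF, −78 °C, 5 added to the base, 15 min; then transferred into 6 (1.3 equiv), THF, −78 °C; aq. NH4Cl at −78 °C
Reagents that add atoms: none
Why: A hindered lithium amide should remove the most acidic ring proton of the γ-pyrone, the C6–H next to the ring oxygen (as in the C2-lithiation of chromones), and the vinyllithium adds 1,2 to one of the two equivalent ketone carbonyls of the squarate ester (standard organolithium–squarate addition); the new carbinol centre forms racemic, which does not matter because step 4 removes it.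

Step 3
Reactants: 8 rac-4-hydroxy-2,3-dimethoxy-4-[4-oxo-6-(3,4,5-trimethoxyphenyl)-4H-pyran-2-yl]cyclobut-2-en-1-one; 9 benzyl bromide
Product: 10 rac-4-(benzyloxy)-2,3-dimethoxy-4-[4-oxo-6-(3,4,5-trimethoxyphenyl)-4H-pyran-2-yl]cyclobut-2-en-1-one
Conditions: BnBr (5 equiv), Ag2O (2 equiv), 4 Å MS, CH2Cl2, rt, dark
Reagents that add atoms: benzyl bromide (9), BrCc1ccccc1
Why: Purdie-type silver(I) oxide alkylation etherifies the tertiary carbinol under neutral conditions, as is usual for 4-hydroxycyclobutenones, so that neither alkoxide-triggered ring opening nor acid-triggered loss of methanol to a cyclobutenedione should compete.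

Step 4
Reactants: 10 rac-4-(benzyloxy)-2,3-dimethoxy-4-[4-oxo-6-(3,4,5-trimethoxyphenyl)-4H-pyran-2-yl]cyclobut-2-en-1-one
Product: 13 8-(benzyloxy)-5-hydroxy-6,7-dimethoxy-2-(3,4,5-trimethoxyphenyl)-4H-chromen-4-one, via dienylketene 11 (not isolated), via dienone tautomer 12 (not isolated)
Conditions: PhMe (0.02 M, degassed), 110 °C, Ar
Reagents that add atoms: none
Why: Heating cleaves the C1–C4 bond of the cyclobutenone in a conrotatory 4π electrocyclic opening in which the C4 benzyloxy donor turns outward, so that in dienylketene 11 the pyranonyl group sits on the same side as the ketene. The electrophilic ketene carbon then bonds to pyranone C5, the nucleophilic α-carbon of the vinylogous ester, in a thermal disrotatory 6π electrocyclisation that forms the C4a–C5 bond and closes carbocyclic ring A as dienone 12, whose C4a–H enolises irreversibly to the chelated phenol 13. This is the Moore rearrangement, established for 4-alkenyl-, 4-aryl- and 4-heteroaryl-4-alkoxycyclobutenones derived from squarate esters, with the pyranone C5=C6 bond taking the part of the alkenyl unit. No stereocentre results: the carbinol carbon of 10 becomes sp2 on ring opening and the transient C4a centre of 12 is lost on aromatisation. The step needs torquoselectivity, secured by the strong preference of the C4 oxygen donor for outward rotation, and regioselectivity, secured because the attachment carbon (pyranone C6) has only one carbon neighbour, C5, the other neighbour being O1. Because the former ketene oxygen is released as a free phenol at C5 while the C8 oxygen stays benzylated, the two para oxygens leave the step already distinguished.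

Step 5
Reactants: 13 8-(benzyloxy)-5-hydroxy-6,7-dimethoxy-2-(3,4,5-trimethoxyphenyl)-4H-chromen-4-one; 14 dimethyl sulfate
Product: 15 8-(benzyloxy)-5,6,7-trimethoxy-2-(3,4,5-trimethoxyphenyl)-4H-chromen-4-one
Conditions: Me2SO4 (5 equiv), K2CO3 (excess), acetone, reflux
Reagents that add atoms: dimethyl sulfate (14), COS(=O)(=O)OC
Why: Williamson O-methylation of the only acidic site; the 5-OH is hydrogen-bonded to C4=O and flanked by the 6-OMe, hence excess reagent and prolonged reflux, conditions under which the benzyl ether, the methyl ethers and the pyranone are inert.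

Step 6
Reactants: 15 8-(benzyloxy)-5,6,7-trimethoxy-2-(3,4,5-trimethoxyphenyl)-4H-chromen-4-one
Product: 16 8-hydroxy-5,6,7-trimethoxy-2-(3,4,5-trimethoxyphenyl)-4H-chromen-4-one (8-hydroxy-5,6,7,3',4',5'-hexamethoxyflavone)
Conditions: H2 (1 atm), 10% Pd/C, EtOAc–MeOH, rt
Reagents that add atoms: none
Why: Catalytic hydrogenolysis cleaves the benzyl–oxygen bond of the aryl benzyl ether to free the 8-OH, while the conjugated C2=C3 bond and the methyl ethers are reduced far more slowly, so the reaction is stopped once 15 is consumed.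

**Compound list**

1 | (E)-4-methoxybut-3-en-2-one | CO/C=C/C(C)=O | starting material
2 | 3,4,5-trimethoxybenzoyl chloride | COc1cc(C(Cl)=O)cc(OC)c1OC | starting material
3 | lithium (E)-4-methoxybuta-1,3-dien-2-olate | [Li]OC(=C)/C=C/OC | intermediate (not isolated)
4 | (E)-5-methoxy-1-(3,4,5-trimethoxyphenyl)pent-4-ene-1,3-dione (largely enolised) | COc1cc(C(=O)CC(=O)/C=C/OC)cc(OC)c1OC | intermediate (not isolated)
5 | 2-(3,4,5-trimethoxyphenyl)-4H-pyran-4-one | COc1cc(-c2cc(=O)cco2)cc(OC)c1OC | intermediate
6 | dimethyl squarate (3,4-dimethoxycyclobut-3-ene-1,2-dione) | COC1=C(OC)C(=O)C1=O | starting material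
7 | [4-oxo-6-(3,4,5-trimethoxyphenyl)-4H-pyran-2-yl]lithium | [Li]c1cc(=O)cc(-c2cc(OC)c(OC)c(OC)c2)o1 | intermediate (not isolated)
8 | rac-4-hydroxy-2,3-dimethoxy-4-[4-oxo-6-(3,4,5-trimethoxyphenyl)-4H-pyran-2-yl]cyclobut-2-en-1-one | COC1=C(OC)C(O)(c2cc(=O)cc(-c3cc(OC)c(OC)c(OC)c3)o2)C1=O | intermediate
9 | benzyl bromide | BrCc1ccccc1 | starting material
10 | rac-4-(benzyloxy)-2,3-dimethoxy-4-[4-oxo-6-(3,4,5-trimethoxyphenyl)-4H-pyran-2-yl]cyclobut-2-en-1-one | COC1=C(OC)C(OCc2ccccc2)(c2cc(=O)cc(-c3cc(OC)c(OC)c(OC)c3)o2)C1=O | intermediate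
11 | (3Z)-4-(benzyloxy)-2,3-dimethoxy-4-[4-oxo-6-(3,4,5-trimethoxyphenyl)-4H-pyran-2-yl]buta-1,3-dien-1-one (pyranonyl cis to the ketene carbon) | O=C=C(OC)/C(OC)=C(/OCc1ccccc1)c1cc(=O)cc(-c2cc(OC)c(OC)c(OC)c2)o1 | intermediate (not isolated)
12 | rac-8-(benzyloxy)-6,7-dimethoxy-2-(3,4,5-trimethoxyphenyl)-4aH-chromene-4,5-dione | COC1=C(OC)C(=O)C2C(=O)C=C(c3cc(OC)c(OC)c(OC)c3)OC2=C1OCc1ccccc1 | intermediate (not isolated)
13 | 8-(benzyloxy)-5-hydroxy-6,7-dimethoxy-2-(3,4,5-trimethoxyphenyl)-4H-chromen-4-one | COc1cc(-c2cc(=O)c3c(O)c(OC)c(OC)c(OCc4ccccc4)c3o2)cc(OC)c1OC | intermediate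
14 | dimethyl sulfate | COS(=O)(=O)OC | starting material
15 | 8-(benzyloxy)-5,6,7-trimethoxy-2-(3,4,5-trimethoxyphenyl)-4H-chromen-4-one | COc1cc(-c2cc(=O)c3c(OC)c(OC)c(OC)c(OCc4ccccc4)c3o2)cc(OC)c1OC | intermediate
16 | 8-hydroxy-5,6,7-trimethoxy-2-(3,4,5-trimethoxyphenyl)-4H-chromen-4-one | COc1cc(-c2cc(=O)c3c(OC)c(OC)c(OC)c(O)c3o2)cc(OC)c1OC | target

**Step count and risks**

Total steps: 6. Longest linear sequence: 6 (1/2 → 5 → 8 → 10 → 13 → 15 → 16; squarate 6 enters in step 2).

Steps most likely to fail:

1. Step 2. Deprotonation may be incomplete or go to the wrong site (C3/C5 of the pyranone or the aryl positions ortho to methoxy), and the lithiated γ-pyrone may decay by adding to unmetalated pyranone before it reaches the squarate. Fallback, from 5 back to 8: zincation with the Lewis-acid-free base TMPZnCl·LiCl (THF, 25 °C), which metalates γ-pyrone rings next to the ring oxygen and should give a species that is stable at room temperature, the C6-zincated pyranone F1. Iodolysis (I2, THF, 0 °C) then gives 2-iodo-6-(3,4,5-trimethoxyphenyl)-4H-pyran-4-one F2, which can be purified and its regiochemistry proven. Iodine–magnesium exchange (iPrMgCl·LiCl, THF, −78 °C), which at this temperature should outrun addition to the doubly vinylogous ester carbonyl, gives the pyranonylmagnesium chloride F3, and addition of 6 at −78 °C returns to 8.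

2. Step 4. The cyclobutenone may open without productive closure: if 6π closure onto pyranone C5 is slower than for simple alkenyl groups, the dienylketene could be lost to oligomerisation or to trapping by adventitious nucleophiles. Fallback, from 2 back to 16, building ring A classically and oxidising C8 last: the dianion of commercial 1-(2-hydroxy-4,5,6-trimethoxyphenyl)ethanone F4 (LiHMDS, THF, −78 °C) is C-acylated with 2 (Baker–Venkataraman-type) to 1-(2-hydroxy-4,5,6-trimethoxyphenyl)-3-(3,4,5-trimethoxyphenyl)propane-1,3-dione F5. Cyclodehydration (cat. H2SO4, AcOH, 100 °C) gives 5,6,7-trimethoxy-2-(3,4,5-trimethoxyphenyl)-4H-chromen-4-one F6. NBS (MeCN, rt) should brominate the only free ring A position, C8, activated by O1, 7-OMe and 5-OMe, to give 8-bromo-5,6,7-trimethoxy-2-(3,4,5-trimethoxyphenyl)-4H-chromen-4-one F7. Miyaura borylation (B2pin2, PdCl2(dppf), KOAc, dioxane, 90 °C) gives the 8-pinacolboronate flavone F8, and oxidation (NaBO3·4H2O, THF–H2O, rt) gives 16 directly.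

3. Step 3. Etherification of the hindered tertiary carbinol may be slow, with loss of methanol to the cyclobutenedione or premature ring opening of the free hydroxycyclobutenone on long exposure. Fallback, from 8 back to 13, differentiating the para oxygens by chelation instead of by alkylation before ring expansion: the free carbinol 8 is heated as in step 4 (degassed PhMe, 110 °C, Ar). The same ring opening and closure should give the hydroquinone 5,8-dihydroxy-6,7-dimethoxy-2-(3,4,5-trimethoxyphenyl)-4H-chromen-4-one F9, handled under argon. The non-chelated 8-OH is then benzylated selectively with 9 (1.05 equiv, K2CO3, acetone, rt), the 5-OH being held back by its hydrogen bond to C4=O, which returns to 13.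

**Further compounds**

F1 | step 2 | chloro[4-oxo-6-(3,4,5-trimethoxyphenyl)-4H-pyran-2-yl]zinc | Cl[Zn]c1cc(=O)cc(-c2cc(OC)c(OC)c(OC)c2)o1
F2 | step 2 | 2-iodo-6-(3,4,5-trimethoxyphenyl)-4H-pyran-4-one | Ic1cc(=O)cc(-c2cc(OC)c(OC)c(OC)c2)o1
F3 | step 2 | chloro[4-oxo-6-(3,4,5-trimethoxyphenyl)-4H-pyran-2-yl]magnesium | Cl[Mg]c1cc(=O)cc(-c2cc(OC)c(OC)c(OC)c2)o1
F4 | step 4 | 1-(2-hydroxy-4,5,6-trimethoxyphenyl)ethanone | CC(=O)c1c(O)cc(OC)c(OC)c1OC
F5 | step 4 | 1-(2-hydroxy-4,5,6-trimethoxyphenyl)-3-(3,4,5-trimethoxyphenyl)propane-1,3-dione | COc1cc(C(=O)CC(=O)c2c(O)cc(OC)c(OC)c2OC)cc(OC)c1OC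
F6 | step 4 | 5,6,7-trimethoxy-2-(3,4,5-trimethoxyphenyl)-4H-chromen-4-one | COc1cc(-c2cc(=O)c3c(OC)c(OC)c(OC)cc3o2)cc(OC)c1OC
F7 | step 4 | 8-bromo-5,6,7-trimethoxy-2-(3,4,5-trimethoxyphenyl)-4H-chromen-4-one | COc1cc(-c2cc(=O)c3c(OC)c(OC)c(OC)c(Br)c3o2)cc(OC)c1OC
F8 | step 4 | 5,6,7-trimethoxy-8-(4,4,5,5-tetramethyl-1,3,2-dioxaborolan-2-yl)-2-(3,4,5-trimethoxyphenyl)-4H-chromen-4-one | COc1cc(-c2cc(=O)c3c(OC)c(OC)c(OC)c(B4OC(C)(C)C(C)(C)O4)c3o2)cc(OC)c1OC
F9 | step 3 | 5,8-dihydroxy-6,7-dimethoxy-2-(3,4,5-trimethoxyphenyl)-4H-chromen-4-one | COc1cc(-c2cc(=O)c3c(O)c(OC)c(OC)c(O)c3o2)cc(OC)c1OC
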